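With C1′ and C3′ raised to the carbonyl level (C1′ = carbinol carbon on the oxazole, C6′ = methyl), the chain C1′–C5′ closes through O5′ onto C1′. This gives a six-membered 2,3-dihydro-4H-pyran-4-one ring in which the C4′ myristoyloxy and C5′ methyl groups are cis. The ring is cut at C4′–C5′ and O5′–C1′. C5′–C6′ becomes acetaldehyde, and C1′–C4′ becomes a (1Z,3Z)-1,3-bis(silyloxy)diene that carries the bis-oxazole at C1′ and the myristate at C4′. One enantioselective Cr(III)-catalysed hetero-Diels–Alder reaction makes both bonds, the ring and the C4′/C5′ stereocentres. C3′ is then set from the ring (Luche). O5′ is released by hydration and ring opening. C1′ is set from C3′ (Narasaka–Prasad).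

Key step: step 9

Remark (assumption): the (1R,2S)-aminoindanol-derived Cr(III) catalyst is taken to leave the Re face of acetaldehyde open, as it does for other unbranched aliphatic aldehydes; should the sense prove opposite, its enantiomer is used with no other change.

Step 1
Reactants: 1 oxazol-5-ylmethanol
Product: 2 5-(chloromethyl)oxazole
Conditions: SOCl2 (1.2 equiv), CH2Cl2, 0 °C → rt; cold aq NaHCO3; kept as a dried, cold solution
Reagents that add atoms: thionyl chloride, O=S(Cl)Cl
Why: Deoxychlorination of a primary heteroarylmethyl alcohol through its chlorosulfite (SN2 by chloride) is routine, and keeping the free base cold and dilute avoids slow self-quaternisation at nitrogen.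

Step 2
Reactants: 2 5-(chloromethyl)oxazole; 3 ethyl 2-chlorooxazole-4-carboxylate
Product: 5 ethyl 2-(oxazol-5-ylmethyl)oxazole-4-carboxylate, via oxazol-5-ylmethylzinc chloride 4 (not isolated)
Conditions: Zn dust, LiCl, THF, 25 °C; then 3, Pd(OAc)2 (2 mol %), SPhos (4 mol %), THF, 25 → 40 °C
Reagents that add atoms: none
Why: LiCl-assisted zinc insertion into a heteroarylmethyl chloride followed by Negishi cross-coupling is established for this reagent class, the C2–Cl bond of 3 (flanked by O1 and N3 and activated by the ester) adds readily to Pd(0), and the organozinc is too weak a base to touch the ester or the acidic CH2 of the product.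

Step 3
Reactants: 5 ethyl 2-(oxazol-5-ylmethyl)oxazole-4-carboxylate
Product: 6 N-methoxy-N-methyl-2-(oxazol-5-ylmethyl)oxazole-4-carboxamide
Conditions: MeNH(OMe)·HCl, AlMe3, CH2Cl2, 0 °C → rt; aq Rochelle salt
Reagents that add atoms: N,O-dimethylhydroxylamine hydrochloride, CNOC.Cl
Why: Weinreb amide formation by aluminium-amide aminolysis of the ester works because the aluminium amide attacks the coordinated carbonyl yet is far less basic than a magnesium or lithium amide, so the CH2 between the oxazoles and the C2–H of the terminal oxazole are not metallated.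

Step 4
Reactants: 6 N-methoxy-N-methyl-2-(oxazol-5-ylmethyl)oxazole-4-carboxamide
Product: 7 1-[2-(oxazol-5-ylmethyl)oxazol-4-yl]ethan-1-one
Conditions: MeMgBr (1.2 equiv), THF, −78 → −30 °C; pH 7 buffer
Reagents that add atoms: methylmagnesium bromide, C[Mg]Br
Why: Grignard addition to a Weinreb amide stops at the ketone stage because of the stable magnesium chelate, and at low temperature with only a slight excess of reagent this chelation-assisted addition should outrun deprotonation of the oxazole C2–H or the bridging CH2.

Step 5
Reactants: 8 glycolic acid; 9 tetradecanoyl (myristoyl) chloride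
Product: 10 (tetradecanoyloxy)acetic acid
Conditions: neat, 70 °C (HCl vented); H2O work-up; recrystallisation from hexane
Reagents that add atoms: none
Why: Base-free O-acylation of an α-hydroxy acid by an acid chloride is the classical route to acyloxyacetic acids, any mixed anhydride is hydrolysed in the work-up, and recrystallisation removes myristic acid.

Step 6
Reactants: 10 (tetradecanoyloxy)acetic acid
Product: 11 (tetradecanoyloxy)acetyl chloride
Conditions: (COCl)2, DMF (cat.), CH2Cl2, 0 °C → rt; evaporate, use crude
Reagents that add atoms: oxalyl chloride, O=C(Cl)C(=O)Cl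
Why: Acid chloride formation through the catalytic Vilsmeier-type chloroiminium salt runs cold and without base, which leaves the ester untouched.

Step 7
Reactants: 7 1-[2-(oxazol-5-ylmethyl)oxazol-4-yl]ethan-1-one; 11 (tetradecanoyloxy)acetyl chloride
Product: 12 2,4-dioxo-4-[2-(oxazol-5-ylmethyl)oxazol-4-yl]butyl tetradecanoate
Conditions: MgBr2·OEt2 (2.5 equiv), i-Pr2NEt (3 equiv), CH2Cl2, 0 °C → rt; aq citric acid
Reagents that add atoms: none
Why: In this soft-enolisation crossed-Claisen C-acylation, Mg(II) held between N3 and the ketone oxygen acidifies the methyl group enough for a tertiary amine, the magnesium enolate is acylated at carbon, and the product rests as its inert magnesium diketonate, so neither the myristate nor the bridging CH2 meets a strong base.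

Step 8
Reactants: 12 2,4-dioxo-4-[2-(oxazol-5-ylmethyl)oxazol-4-yl]butyl tetradecanoate
Product: 13 (1Z,3Z)-2,4-bis[(tert-butyldimethylsilyl)oxy]-4-[2-(oxazol-5-ylmethyl)oxazol-4-yl]buta-1,3-dien-1-yl tetradecanoate
Conditions: TBSOTf (2.3 equiv), Et3N (4 equiv), Et2O, 0 °C → rt; pentane/aq NaHCO3; Et3N-deactivated SiO2
Reagents that add atoms: tert-butyldimethylsilyl triflate, CC(C)(C)[Si](C)(C)OS(=O)(=O)C(F)(F)F
Why: In this double enol silylation with silyl triflate and amine the chelated enol is capped first and C4′, the only remaining enolisable position next to a carbonyl, is then deprotonated with the acyloxy group turned away from C2′ to avoid allylic strain, which gives the (Z)-enol ester as known for 1-acyloxy-4-alkoxybut-3-en-2-ones, and TBS is preferred to TMS so that the diene survives isolation.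

Step 9
Reactants: 13 (1Z,3Z)-2,4-bis[(tert-butyldimethylsilyl)oxy]-4-[2-(oxazol-5-ylmethyl)oxazol-4-yl]buta-1,3-dien-1-yl tetradecanoate; 14 acetaldehyde
Product: 16 (2S,3R)-2-methyl-6-[2-(oxazol-5-ylmethyl)oxazol-4-yl]-4-oxo-3,4-dihydro-2H-pyran-3-yl tetradecanoate, via primary cycloadduct 15 (not isolated)
Conditions: Cr(III) hexafluoroantimonate complex of the tridentate Schiff base from (1R,2S)-1-aminoindan-2-ol and 3-(1-adamantyl)-2-hydroxy-5-methylbenzaldehyde (10 mol %), 4 Å MS, freshly distilled MeCHO (10 equiv), t-BuOMe, 4 °C → rt, sealed; then TFA, CH2Cl2, 0 °C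
Reagents that add atoms: none
Why: Proposed new method: the aldehyde, bound to chromium through the lone pair anti to its methyl group, should meet the s-cis diene in a concerted but strongly asynchronous [4+2] cycloaddition in which C4′–C5′ bonding leads and O5′–C1′ bonding follows, after which TFA cleaves the C3′ enol silane of 15 and expels silanol from C1′ to give the vinylogous ester 16. The closest known reactions are the Lewis acid catalysed cyclocondensation of 4-acyloxy-1-alkoxy-3-silyloxybutadienes with acetaldehyde and the Cr(III) Schiff-base catalysed hetero-Diels–Alder reaction of 4-substituted silyloxydienes with aliphatic aldehydes; what has not been shown is a diene terminus that bears both a silyloxy and a heteroaryl group under such a catalyst. The pyran ring closes in the cycloaddition itself, and if crowding at C1′ turns the process into a Mukaiyama aldol addition the same ring forms during the acid treatment by 6-endo-trig addition of O5′ to C1′ of the β-silyloxy enone followed by loss of silanol. C5′ (S) is fixed by the ligand, which leaves only the Re face of the bound aldehyde open. C4′ (R) is fixed relative to C5′ because the (Z)-enol ester points the acyloxy group outward while the bulky metal fragment sits exo and so places the methyl group endo, and an outward diene substituent and an endo dienophile substituent end up cis. The step needs C4′ rather than C2′ as the nucleophilic carbon and endo rather than exo topology: the first is secured by both silyloxy groups pushing electron density to C4′, the second by the diene geometry fixed in step 8, whereas the C1′=C2′ geometry is irrelevant because C1′ returns to sp2.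

Step 10
Reactants: 16 (2S,3R)-2-methyl-6-[2-(oxazol-5-ylmethyl)oxazol-4-yl]-4-oxo-3,4-dihydro-2H-pyran-3-yl tetradecanoate
Product: 17 (2S,3S,4S)-4-hydroxy-2-methyl-6-[2-(oxazol-5-ylmethyl)oxazol-4-yl]-3,4-dihydro-2H-pyran-3-yl tetradecanoate (all-cis)
Conditions: NaBH4, CeCl3·7H2O, MeOH–CH2Cl2, −78 °C; AcOH then pH 7 buffer at −78 °C
Reagents that add atoms: none
Why: In this Luche 1,2-reduction the half-chair holds the C5′ methyl equatorial and the C4′ acyloxy group axial, hydride enters C3′ from the face opposite that ester, so the new hydroxyl is pseudo-equatorial and cis to it (3′S), and the cold buffered quench suppresses an O4′→O3′ acyl shift.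

Step 11
Reactants: 17 (2S,3S,4S)-4-hydroxy-2-methyl-6-[2-(oxazol-5-ylmethyl)oxazol-4-yl]-3,4-dihydro-2H-pyran-3-yl tetradecanoate
Product: 18 (2S,3S,4S,6S)-4,6-dihydroxy-2-methyl-6-[2-(oxazol-5-ylmethyl)oxazol-4-yl]tetrahydro-2H-pyran-3-yl tetradecanoate (hemiketal, drawn as the anomer with axial OH)
Conditions: Ph3P·HBr (10 mol %), THF–H2O 9:1, 0 °C → rt; aq NaHCO3
Reagents that add atoms: water, O
Why: In this Markovnikov acid-catalysed hydration of a glycal-type enol ether, C2′ is protonated and the C1′ oxocarbenium ion stabilised by O5′ takes up water, the weak catalytic acid is one known to add oxygen nucleophiles to glycals without Ferrier-type ionisation at C3′, and the C1′ configuration is of no consequence because it equilibrates by ring opening.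

Step 12
Reactants: 18 (2S,3S,4S,6S)-4,6-dihydroxy-2-methyl-6-[2-(oxazol-5-ylmethyl)oxazol-4-yl]tetrahydro-2H-pyran-3-yl tetradecanoate
Product: 21 target (2S,3R,4S,6R)-2,4,6-trihydroxy-6-[2-(oxazol-5-ylmethyl)oxazol-4-yl]hexan-3-yl tetradecanoate, via open-chain hydroxy ketone 19 (not isolated), via diethylboron chelate 20 (not isolated)
Conditions: Et2BOMe (1.2 equiv), THF–MeOH 4:1, −78 °C; NaBH4, −78 → −40 °C; AcOH; repeated evaporation from MeOH (boron leaves as volatile Et2BOMe)
Reagents that add atoms: none
Why: In this Narasaka–Prasad reduction the open-chain tautomer 19 is drained from the hemiketal equilibrium as the six-membered O3′–B–O=C1′ chelate 20, external hydride attacks its half-chair axially, opposite the equatorial C3′ side chain, to give the 1,3-syn diol, that is (1′R) from (3′S), and the non-basic, non-oxidative work-up protects the C4′ ester from migration.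

Compound list
1 | oxazol-5-ylmethanol | OCc1cnco1 | starting material
2 | 5-(chloromethyl)oxazole | ClCc1cnco1 | intermediate
3 | ethyl 2-chlorooxazole-4-carboxylate | CCOC(=O)c1coc(Cl)n1 | starting material
4 | oxazol-5-ylmethylzinc chloride (formed in situ) | Cl[Zn]Cc1cnco1 | intermediate
5 | ethyl 2-(oxazol-5-ylmethyl)oxazole-4-carboxylate | CCOC(=O)c1coc(Cc2cnco2)n1 | intermediate
6 | N-methoxy-N-methyl-2-(oxazol-5-ylmethyl)oxazole-4-carboxamide | CON(C)C(=O)c1coc(Cc2cnco2)n1 | intermediate
7 | 1-[2-(oxazol-5-ylmethyl)oxazol-4-yl]ethan-1-one | CC(=O)c1coc(Cc2cnco2)n1 | intermediate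
8 | glycolic acid | OCC(=O)O | starting material
9 | tetradecanoyl (myristoyl) chloride | CCCCCCCCCCCCCC(=O)Cl | starting material
10 | (tetradecanoyloxy)acetic acid | CCCCCCCCCCCCCC(=O)OCC(=O)O | intermediate
11 | (tetradecanoyloxy)acetyl chloride | CCCCCCCCCCCCCC(=O)OCC(=O)Cl | intermediate
12 | 2,4-dioxo-4-[2-(oxazol-5-ylmethyl)oxazol-4-yl]butyl tetradecanoate (drawn as diketo form) | CCCCCCCCCCCCCC(=O)OCC(=O)CC(=O)c1coc(Cc2cnco2)n1 | intermediate
13 | (1Z,3Z)-2,4-bis[(tert-butyldimethylsilyl)oxy]-4-[2-(oxazol-5-ylmethyl)oxazol-4-yl]buta-1,3-dien-1-yl tetradecanoate | CCCCCCCCCCCCCC(=O)O/C=C(O[Si](C)(C)C(C)(C)C)/C=C(\O[Si](C)(C)C(C)(C)C)c1coc(Cc2cnco2)n1 | intermediate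
14 | acetaldehyde | CC=O | starting material
15 | (2S,3R,6R)-4,6-bis[(tert-butyldimethylsilyl)oxy]-2-methyl-6-[2-(oxazol-5-ylmethyl)oxazol-4-yl]-3,6-dihydro-2H-pyran-3-yl tetradecanoate (endo cycloadduct, formed in situ) | CCCCCCCCCCCCCC(=O)O[C@H]([C@H](C)O1)C(O[Si](C)(C)C(C)(C)C)=C[C@@]1(O[Si](C)(C)C(C)(C)C)c2coc(Cc3cnco3)n2 | intermediate
16 | (2S,3R)-2-methyl-6-[2-(oxazol-5-ylmethyl)oxazol-4-yl]-4-oxo-3,4-dihydro-2H-pyran-3-yl tetradecanoate (methyl and acyloxy cis) | CCCCCCCCCCCCCC(=O)O[C@H]([C@H](C)O1)C(=O)C=C1c2coc(Cc3cnco3)n2 | intermediate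
17 | (2S,3S,4S)-4-hydroxy-2-methyl-6-[2-(oxazol-5-ylmethyl)oxazol-4-yl]-3,4-dihydro-2H-pyran-3-yl tetradecanoate (all-cis) | CCCCCCCCCCCCCC(=O)O[C@H]([C@H](C)O1)[C@@H](O)C=C1c2coc(Cc3cnco3)n2 | intermediate
18 | (2S,3S,4S,6S)-4,6-dihydroxy-2-methyl-6-[2-(oxazol-5-ylmethyl)oxazol-4-yl]tetrahydro-2H-pyran-3-yl tetradecanoate | CCCCCCCCCCCCCC(=O)O[C@H]([C@H](C)O1)[C@@H](O)C[C@@]1(O)c2coc(Cc3cnco3)n2 | intermediate
19 | (2S,3R,4S)-2,4-dihydroxy-6-oxo-6-[2-(oxazol-5-ylmethyl)oxazol-4-yl]hexan-3-yl tetradecanoate (open-chain tautomer of 18, formed in situ) | CCCCCCCCCCCCCC(=O)O[C@H]([C@H](C)O)[C@@H](O)CC(=O)c1coc(Cc2cnco2)n1 | intermediate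
20 | C3′-O-diethylboryl derivative of 19, boron chelated by the C1′ carbonyl oxygen (formed in situ) | CCCCCCCCCCCCCC(=O)O[C@H]([C@H](C)O)[C@@H](OB(CC)CC)CC(=O)c1coc(Cc2cnco2)n1 | intermediate
21 | (2S,3R,4S,6R)-2,4,6-trihydroxy-6-[2-(oxazol-5-ylmethyl)oxazol-4-yl]hexan-3-yl tetradecanoate, that is (1′R,3′S,4′R,5′S) | CCCCCCCCCCCCCC(=O)O[C@H]([C@H](C)O)[C@@H](O)C[C@@H](O)c1coc(Cc2cnco2)n1 | target

Total step count: 12. Longest linear sequence: 10 (steps 1–4 and 7–12).

Steps most likely to fail

1. Step 9.
- Binding of the oxazole nitrogens to chromium may slow turnover.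
- Crowding at C1′ may divert the reaction into an open aldol pathway, which would erode both the cis preference and the facial control.
- Acetaldehyde may self-condense while it waits.
- The fallback gives up the cycloaddition for a chiral-pool acylation that uses only known reactions. It sets out from 7 and 9 and comes back at 16.
- O-tert-butyl-D-threonine F1 (purchased) is diazotised (NaNO2, dilute H2SO4, 0 °C). Net retention through the α-lactone gives (2R,3S)-3-tert-butoxy-2-hydroxybutanoic acid F2.
- Acylation of F2 with 9 (pyridine, CH2Cl2) gives (2R,3S)-3-tert-butoxy-2-(tetradecanoyloxy)butanoic acid F3.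
- F3 is activated with C6F5OH and EDC as its pentafluorophenyl ester F4.
- F4 acylates 7 at carbon under the conditions of step 7 to give (2S,3R)-2-tert-butoxy-4,6-dioxo-6-[2-(oxazol-5-ylmethyl)oxazol-4-yl]hexan-3-yl tetradecanoate F5.
- TFA in CH2Cl2 removes the tert-butyl group, and the freed O5′–H cyclodehydrates onto C1′ to give 16. A competing furanone closure is blocked because O4′ is already acylated.

2. Step 11.
- Acid may ionise the allylic C3′ hydroxyl (Ferrier-type).
- Acid may dehydrate the β-hydroxy ketone tautomer into conjugation with the oxazole.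
- Acid may promote an acyl shift between O4′ and its neighbours.
- The fallback replaces proton-initiated hydration by halogen-initiated hydration under near-neutral conditions. It sets out from 17 and comes back at 18.
- NIS in MeCN–H2O at 0 °C should give the C2′-iodo hemiketal F6, drawn as the trans-diaxial adduct.
- Radical deiodination of F6 (Bu3SnH, Et3B/air, toluene, 0 °C) erases the C2′ centre and delivers 18.

3. Step 12.
- Ring opening of the hemiketal may be slow at low temperature.
- Boron may be distributed over O3′ and O5′.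
- Either effect would lead to incomplete conversion or poor facial selectivity at C1′.
- The fallback changes from substrate control to reagent control. It sets out from 18, comes back at 21, and makes no new compound (F0).
- Noyori–Ikariya transfer hydrogenation with RuCl[(R,R)-TsDPEN](p-cymene) and HCO2H–Et3N at rt acts on the equilibrating ketone. The heteroaryl/alkyl differentiation of the catalyst should give the (1′R) carbinol independently of chelation.

Further compounds
F1 | step 9 | O-tert-butyl-D-threonine (purchased) | N[C@H]([C@H](C)OC(C)(C)C)C(=O)O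
F2 | step 9 | (2R,3S)-3-tert-butoxy-2-hydroxybutanoic acid | O[C@H]([C@H](C)OC(C)(C)C)C(=O)O
F3 | step 9 | (2R,3S)-3-tert-butoxy-2-(tetradecanoyloxy)butanoic acid | CCCCCCCCCCCCCC(=O)O[C@H]([C@H](C)OC(C)(C)C)C(=O)O
F4 | step 9 | pentafluorophenyl (2R,3S)-3-tert-butoxy-2-(tetradecanoyloxy)butanoate | CCCCCCCCCCCCCC(=O)O[C@H]([C@H](C)OC(C)(C)C)C(=O)Oc1c(F)c(F)c(F)c(F)c1F
F5 | step 9 | (2S,3R)-2-tert-butoxy-4,6-dioxo-6-[2-(oxazol-5-ylmethyl)oxazol-4-yl]hexan-3-yl tetradecanoate | CCCCCCCCCCCCCC(=O)O[C@H]([C@H](C)OC(C)(C)C)C(=O)CC(=O)c1coc(Cc2cnco2)n1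
F6 | step 11 | C2′-iodo derivative of hemiketal 18 (iodine axial, trans to the anomeric OH) | CCCCCCCCCCCCCC(=O)O[C@H]([C@H](C)O1)[C@@H](O)[C@@H](I)[C@@]1(O)c2coc(Cc3cnco3)n2
F0 | step 12 | none | none
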